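**Assumption:** the target SMILES has no stereocentre and no stereogenic double bond, so isosinensetin (5,7,8,3',4'-pentamethoxyflavone) is achiral and "single enantiomer" simply means the compound itself.

**Retrosynthetic overview**
1. The pyranone C ring is formed last by cutting O1–C2 and C3–C4 together. This gives salicylaldehyde 5 (aldehyde C–H becomes C4) and aroyl sulfoxonium ylide 9 (carbene carbon becomes C3, ketone carbon becomes C2).
2. The two are joined by Rh(III) aldehyde C–H activation and carbene insertion, then cyclodehydration in the same flask. No acetophenone, chalcone or Baker–Venkataraman ester is used.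
3. Ylide 9 comes from 3,4-dimethoxybenzoyl chloride and dimethylsulfoxonium methylide (B ring bought intact).
4. Aldehyde 5 comes from 1,2,3,5-tetramethoxybenzene by Vilsmeier formylation and chelation-controlled mono-demethylation (A ring bought intact).
5. Ring order: A and B rings are purchased; the C ring is the only ring made, in the last step.

**Route**

Step 1
Reactants: 1 1,2,3,5-tetramethoxybenzene
Product: 3 2,3,4,6-tetramethoxybenzaldehyde, via aryl iminium salt 2 (not isolated)
Conditions: POCl3 (1.2 equiv), DMF, 0 °C → 60 °C; then ice-water, rt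
Reagents that add atoms: N,N-dimethylformamide CN(C)C=O; water O
Why: Vilsmeier–Haack formylation of a strongly activated arene whose only two free positions are equivalent by symmetry, so hydrolysis of iminium 2 gives a single aldehyde.

Step 2
Reactants: 3 2,3,4,6-tetramethoxybenzaldehyde
Product: 5 2-hydroxy-3,4,6-trimethoxybenzaldehyde, via aryloxydichloroborane 4 (not isolated)
Conditions: BCl3 (1.1 equiv, 1 M in CH2Cl2), CH2Cl2, −78 °C → −10 °C; then H2O
Reagents that add atoms: none
Why: Chelation-controlled Lewis-acid ether cleavage, in which BCl3 bound to the formyl oxygen is delivered to an ortho methoxy and the 2-OMe (squeezed between CHO and 3-OMe, twisted out of conjugation, hence more basic and more strained than the 6-OMe) is lost as chloromethane through six-membered boron chelate 4, which at low temperature with one equivalent also resists a second demethylation.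

Step 3
Reactants: 6 trimethylsulfoxonium iodide; 7 3,4-dimethoxybenzoyl chloride
Product: 9 2-[dimethyl(oxo)-λ6-sulfanylidene]-1-(3,4-dimethoxyphenyl)ethan-1-one, via dimethylsulfoxonium methylide 8 (not isolated)
Conditions: 6 (3 equiv), KOtBu (3 equiv), THF, reflux 2 h; then 7 (1 equiv), 0 °C → rt
Reagents that add atoms: none
Why: Corey–Chaykovsky-type acylation of the sulfoxonium methylide, in which 8 attacks the aroyl chloride and a second equivalent of 8 deprotonates the acylsulfoxonium salt to give the stabilised, bench-stable β-keto sulfoxonium ylide.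

Step 4
Reactants: 5 2-hydroxy-3,4,6-trimethoxybenzaldehyde; 9 2-[dimethyl(oxo)-λ6-sulfanylidene]-1-(3,4-dimethoxyphenyl)ethan-1-one
Product: 11 isosinensetin (5,7,8,3',4'-pentamethoxyflavone), via hydroxyaryl diketone 10 (not isolated)
Conditions: [Cp*RhCl2]2 (4 mol %), AgSbF6 (16 mol %), PivOH (1 equiv), DCE, 100 °C; then TsOH·H2O (20 mol %), 80 °C
Reagents that add atoms: none
Why: Rh(III)-catalysed, phenol-directed aldehyde C–H activation gives an acyl rhodacycle that forms a Rh carbene from the ylide with loss of DMSO, and migratory insertion plus protodemetalation (C–H acylmethylation) give diketone 10, whose acid-catalysed cyclodehydration through the only free phenol (the one next to the 3-OMe) can give only the 5,7,8-pattern and creates no stereocentre.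

**Compound list**
1 | 1,2,3,5-tetramethoxybenzene | COc1cc(OC)c(OC)c(OC)c1 | starting material
2 | N-methyl-N-[(2,3,4,6-tetramethoxyphenyl)methylidene]methanaminium dichlorophosphate | COc1cc(OC)c(C=[N+](C)C)c(OC)c1OC.[O-]P(=O)(Cl)Cl | intermediate
3 | 2,3,4,6-tetramethoxybenzaldehyde | COc1cc(OC)c(C=O)c(OC)c1OC | intermediate
4 | dichloro(2-formyl-3,5,6-trimethoxyphenoxy)borane (carbonyl-chelated) | COc1cc(OC)c(C=O)c(OB(Cl)Cl)c1OC | intermediate
5 | 2-hydroxy-3,4,6-trimethoxybenzaldehyde | COc1cc(OC)c(C=O)c(O)c1OC | intermediate
6 | trimethylsulfoxonium iodide | C[S+](C)(C)=O.[I-] | starting material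
7 | 3,4-dimethoxybenzoyl chloride | COc1ccc(C(=O)Cl)cc1OC | starting material
8 | dimethylsulfoxonium methylide | C=S(C)(C)=O | intermediate
9 | 2-[dimethyl(oxo)-λ6-sulfanylidene]-1-(3,4-dimethoxyphenyl)ethan-1-one | COc1ccc(C(=O)C=S(C)(C)=O)cc1OC | intermediate
10 | 1-(3,4-dimethoxyphenyl)-3-(2-hydroxy-3,4,6-trimethoxyphenyl)propane-1,3-dione | COc1ccc(C(=O)CC(=O)c2c(OC)cc(OC)c(OC)c2O)cc1OC | intermediate
11 | isosinensetin, 2-(3,4-dimethoxyphenyl)-5,7,8-trimethoxy-4H-chromen-4-one | COc1ccc(-c2cc(=O)c3c(OC)cc(OC)c(OC)c3o2)cc1OC | target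

**Step count**
Total steps: 4. Longest linear sequence: 3 steps (1 → 3 → 5 → 11); step 3 is a one-step side branch.

**Three steps most likely to fail, with fallbacks**

Step 4 is the riskiest. The aldehyde is electron-rich and flanked on both sides, so rhodacycle formation may be slow, and decarbonylation or O–H insertion of the carbene may compete. The fallback sets out from 5 and comes back at 11, replacing C–H activation by an ynone 6-endo closure. Commercial 4-ethynyl-1,2-dimethoxybenzene is deprotonated with n-BuLi in THF at −78 °C to lithium (3,4-dimethoxyphenyl)acetylide F1. Adding 2.2 equiv of it to 5 (one equivalent is consumed by the phenol) gives racemic 2-[3-(3,4-dimethoxyphenyl)-1-hydroxyprop-2-yn-1-yl]-3,5,6-trimethoxyphenol F2. Activated MnO2 in CH2Cl2 oxidises this to 3-(3,4-dimethoxyphenyl)-1-(2-hydroxy-3,4,6-trimethoxyphenyl)prop-2-yn-1-one F3. Et2NH in refluxing EtOH then adds to the ynone to give (E)-3-(diethylamino)-3-(3,4-dimethoxyphenyl)-1-(2-hydroxy-3,4,6-trimethoxyphenyl)prop-2-en-1-one F4, and the phenol displaces the amine by addition–elimination to give 11 without aurone formation.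

Step 2 is next. The 2-OMe and 6-OMe are both ortho to the aldehyde, so selectivity may be incomplete, and over-demethylation is possible. The fallback sets out from 1 and comes back at 10; it gives up the aldehyde and uses a ketone, whose chelate directs more strongly. Friedel–Crafts acetylation of 1 with AcCl/AlCl3 in Et2O gives 2,3,4,6-tetramethoxyacetophenone F5, which the same AlCl3 demethylates in the flask at the flanked ortho methoxy to 2-hydroxy-3,4,6-trimethoxyacetophenone F6. The lithium dianion of F6 (LiHMDS, 3 equiv, THF, −78 °C → rt) is C-acylated by 7 to give diketone 10, which is closed to 11 with TsOH as in the second stage of step 4.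

Step 3 is the least risky of the three. The methylide is moisture-sensitive, double acylation can occur, and 9 is very polar. The fallback sets out from 7 and comes back at 10, using a different carbene precursor. Treating 7 with TMSCHN2 in MeCN/THF at 0 °C gives 2-diazo-1-(3,4-dimethoxyphenyl)ethan-1-one F7. Slow addition of F7 to 5 under the same Cp*Rh(III) catalyst forms the Rh carbene with loss of N2 instead of DMSO and delivers 10, which cyclises to 11 as before.

**Further compounds**
F1 | step 4 | lithium (3,4-dimethoxyphenyl)acetylide | [Li]C#Cc1ccc(OC)c(OC)c1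
F2 | step 4 | racemic 2-[3-(3,4-dimethoxyphenyl)-1-hydroxyprop-2-yn-1-yl]-3,5,6-trimethoxyphenol | COc1ccc(C#CC(O)c2c(OC)cc(OC)c(OC)c2O)cc1OC
F3 | step 4 | 3-(3,4-dimethoxyphenyl)-1-(2-hydroxy-3,4,6-trimethoxyphenyl)prop-2-yn-1-one | COc1ccc(C#CC(=O)c2c(OC)cc(OC)c(OC)c2O)cc1OC
F4 | step 4 | (E)-3-(diethylamino)-3-(3,4-dimethoxyphenyl)-1-(2-hydroxy-3,4,6-trimethoxyphenyl)prop-2-en-1-one | CCN(CC)/C(c1ccc(OC)c(OC)c1)=C/C(=O)c1c(OC)cc(OC)c(OC)c1O
F5 | step 2 | 2,3,4,6-tetramethoxyacetophenone | COc1cc(OC)c(C(C)=O)c(OC)c1OC
F6 | step 2 | 2-hydroxy-3,4,6-trimethoxyacetophenone | COc1cc(OC)c(C(C)=O)c(O)c1OC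
F7 | step 3 | 2-diazo-1-(3,4-dimethoxyphenyl)ethan-1-one | COc1ccc(C(=O)C=[N+]=[N-])cc1OC
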